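**Retrosynthetic overview** (chain numbered C1 at the prenyl end to C24 at the isopropenyl end; stereocentres C7 R, C10 R, C11 R, C22 S)

1. C12–C13 is cut last. Both carbons are C1 of an allylic-alcohol-derived unit and are natively electrophilic; C13 is used with reversed polarity as an allyl carbanion (allylbarium 24 from chloride 21) against the 2,3-epoxy triflate 23.
2. Left half 16 (C1–C12): oxirane by Sharpless epoxidation of allylic alcohol 15; C6–C7 by Zweifel olefination; C7 (R) by a reversed-polarity Hoppe α-oxy carbanion (lithiated carbamate 6) that captures MeBpin. Carbons come from geraniol, 6-methylhept-5-en-2-one and MeBpin.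
3. Right half 21 (C13–C24): from (2E,6E)-farnesol by terminal SeO2 oxidation, then a copper-catalysed SN2′ methylation that sets C22 (S) and the isopropenyl group in one step.
4. Rings: one only, the oxirane, formed in step 8 before the fragment union.

Assumption: geometrically pure geraniol and (2E,6E)-farnesol, (+)-sparteine, D-(−)-diethyl tartrate and both TaniaPhos enantiomers are taken as purchasable.

**Step 1**
Reactants: 1 geraniol
Product: 2 geranyl tert-butyldimethylsilyl ether
Conditions: TBSCl (1.1 equiv), imidazole (1.5 equiv), CH2Cl2, 0 °C → rt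
Reagents that add atoms: tert-butyldimethylsilyl chloride, CC(C)(C)[Si](C)(C)Cl
Why: Imidazole-mediated silylation masks the allylic OH against the organolithium steps and, through the allylic C–O bond, makes the 2,3-alkene less electron-rich than the 6,7-alkene for step 2.

**Step 2**
Reactants: 2 geranyl tert-butyldimethylsilyl ether
Product: 4 (4E)-6-[(tert-butyldimethylsilyl)oxy]-4-methylhex-4-en-1-ol, via secondary ozonide 3 (not isolated)
Conditions: O3/O2 (about 1 equiv, Sudan Red 7B end point), CH2Cl2, −78 °C; then MeOH, NaBH4 (3 equiv), −78 °C → rt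
Reagents that add atoms: ozone, [O-][O+]=O
Why: Chemoselective ozonolysis with reductive work-up: electrophilic ozone cleaves the distal, more electron-rich 6,7-alkene of the geranyl chain, and NaBH4 reduces the ozonide to the primary alcohol (future C7) and propan-2-ol.

**Step 3**
Reactants: 4 (4E)-6-[(tert-butyldimethylsilyl)oxy]-4-methylhex-4-en-1-ol
Product: 5 (4E)-6-[(tert-butyldimethylsilyl)oxy]-4-methylhex-4-en-1-yl N,N-diisopropylcarbamate
Conditions: i-Pr2NCOCl (1.3 equiv), Et3N (1.5 equiv), CH2Cl2, reflux, 24 h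
Reagents that add atoms: N,N-diisopropylcarbamoyl chloride, CC(C)N(C(C)C)C(Cl)=O
Why: O-Carbamoylation installs the Hoppe carbamate, which directs α-lithiation, makes the α-lithio species configurationally stable and later serves as the leaving group.

**Step 4**
Reactants: 5 (4E)-6-[(tert-butyldimethylsilyl)oxy]-4-methylhex-4-en-1-yl N,N-diisopropylcarbamate
Product: 8 tert-butyldimethyl{[(2E,6R)-3-methyl-6-(4,4,5,5-tetramethyl-1,3,2-dioxaborolan-2-yl)hept-2-en-1-yl]oxy}silane, via lithiated carbamate 6 (not isolated), via methylboronate complex 7 (not isolated)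
Conditions: s-BuLi (1.3 equiv), (+)-sparteine (1.3 equiv), Et2O, −78 °C, 5 h; MeBpin (1.5 equiv), −78 °C, 1 h; MgBr2·OEt2 (1.3 equiv), then reflux, 16 h
Reagents that add atoms: 2,4,4,5,5-pentamethyl-1,3,2-dioxaborolane (MeBpin), CB1OC(C)(C)C(C)(C)O1
Why: Hoppe asymmetric deprotonation followed by lithiation–borylation (1,2-metallate rearrangement): s-BuLi/(+)-sparteine removes the pro-R hydrogen to give the (R)-α-oxy carbanion 6, in which the carbinol carbon reacts as a nucleophile; it adds to boron with retention and methyl then migrates from boron to carbon anti to the departing carbamate (inversion), which sets C7 as R.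

**Step 5**
Reactants: 9 6-methylhept-5-en-2-one
Product: 10 N′-[(2E)-6-methylhept-5-en-2-ylidene]-2,4,6-tri(propan-2-yl)benzenesulfonohydrazide
Conditions: 2,4,6-triisopropylbenzenesulfonyl hydrazide (1.0 equiv), MeOH, cat. HCl, rt, 2 h
Reagents that add atoms: 2,4,6-triisopropylbenzenesulfonyl hydrazide, CC(C)c1cc(C(C)C)c(S(=O)(=O)NN)c(C(C)C)c1
Why: Hydrazone condensation gives the E hydrazone (sulfonamide syn to the methyl group), which is what directs the Shapiro deprotonation in step 6 to the methyl side.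

**Step 6**
Reactants: 8 tert-butyldimethyl{[(2E,6R)-3-methyl-6-(4,4,5,5-tetramethyl-1,3,2-dioxaborolan-2-yl)hept-2-en-1-yl]oxy}silane; 10 N′-[(2E)-6-methylhept-5-en-2-ylidene]-2,4,6-tri(propan-2-yl)benzenesulfonohydrazide
Product: 14 tert-butyldimethyl{[(2E,6R)-3,6,11-trimethyl-7-methylidenedodeca-2,10-dien-1-yl]oxy}silane, via vinyllithium 11 (not isolated), via boronate complex 12 (not isolated), via iodoalkylboronate 13 (not isolated)
Conditions: 10 (1.6 equiv), n-BuLi (3.3 equiv), THF, −78 → 0 °C (N2 off), recool to −78 °C; add 8 (1.0 equiv), 30 min; I2 (3 equiv), THF/MeOH, −78 °C, 20 min; NaOMe (6 equiv), MeOH, −78 °C → rt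
Reagents that add atoms: none
Why: Shapiro reaction gives the 1,1-disubstituted vinyllithium regioselectively, and Zweifel olefination then joins it to C7: iodine triggers 1,2-migration of the secondary alkyl group from boron to the alkenyl carbon with retention, and methoxide-induced anti elimination of boron and iodine leaves the C6 exo-methylene, so C7 stays R.

**Step 7**
Reactants: 14 tert-butyldimethyl{[(2E,6R)-3,6,11-trimethyl-7-methylidenedodeca-2,10-dien-1-yl]oxy}silane
Product: 15 (2E,6R)-3,6,11-trimethyl-7-methylidenedodeca-2,10-dien-1-ol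
Conditions: TBAF (1.2 equiv), THF, 0 °C → rt
Reagents that add atoms: none
Why: Fluoride desilylation frees the allylic alcohol needed to direct the epoxidation and touches nothing else.

**Step 8**
Reactants: 15 (2E,6R)-3,6,11-trimethyl-7-methylidenedodeca-2,10-dien-1-ol
Product: 16 [(2R,3R)-3-[(3R)-3,8-dimethyl-4-methylidenenon-7-en-1-yl]-3-methyloxiran-2-yl]methanol
Conditions: Ti(OiPr)4 (10 mol%), D-(−)-diethyl tartrate (12 mol%), t-BuOOH (2 equiv, in decane), 4 Å MS, CH2Cl2, −20 °C
Reagents that add atoms: tert-butyl hydroperoxide, CC(C)(C)OO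
Why: Sharpless asymmetric epoxidation: the titanium-bound allylic alkoxide directs the peroxide to the C10=C11 alkene only, and the D-(−)-tartrate catalyst delivers oxygen to the face that gives the (2R,3R)-oxirane (same sense as geraniol to (2R,3R)-epoxygeraniol), so C10 and C11 are set by the reagent and the E geometry fixes their trans relation.

**Step 9**
Reactants: 17 (2E,6E)-farnesol
Product: 18 (2E,6E)-1-chloro-3,7,11-trimethyldodeca-2,6,10-triene (farnesyl chloride)
Conditions: PPh3 (1.3 equiv), CCl4, reflux, 1 h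
Reagents that add atoms: tetrachloromethane, ClC(Cl)(Cl)Cl
Why: Appel chlorination displaces the oxyphosphonium by chloride at the primary allylic carbon without allylic transposition or loss of E geometry, as in the standard geranyl chloride preparation.

**Step 10**
Reactants: 18 (2E,6E)-1-chloro-3,7,11-trimethyldodeca-2,6,10-triene
Product: 19 (2E,6E,10E)-12-chloro-2,6,10-trimethyldodeca-2,6,10-trien-1-ol
Conditions: SeO2 (0.2 equiv), t-BuOOH (2.5 equiv), salicylic acid (0.1 equiv), CH2Cl2, 0 °C → rt, stopped at partial conversion, 18 recycled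
Reagents that add atoms: tert-butyl hydroperoxide, CC(C)(C)OO (net oxygen source, passed on through SeO2, O=[Se]=O)
Why: Selenium dioxide allylic oxidation (ene reaction, then 2,3-sigmatropic shift) with t-BuOOH as terminal oxidant attacks the terminal gem-dimethyl alkene selectively at its (E)-methyl group and gives the (E)-allylic alcohol.

**Step 11**
Reactants: 19 (2E,6E,10E)-12-chloro-2,6,10-trimethyldodeca-2,6,10-trien-1-ol
Product: 20 (2E,6E,10E)-1-bromo-12-chloro-2,6,10-trimethyldodeca-2,6,10-triene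
Conditions: CBr4 (1.2 equiv), PPh3 (1.2 equiv), CH2Cl2, 0 °C, 30 min
Reagents that add atoms: tetrabromomethane, BrC(Br)(Br)Br
Why: Appel bromination converts only the hydroxyl group, with little free bromide present to exchange the allylic chloride, and so gives two allylic halides of different reactivity.

**Step 12**
Reactants: 20 (2E,6E,10E)-1-bromo-12-chloro-2,6,10-trimethyldodeca-2,6,10-triene
Product: 21 (2E,6E,10S)-1-chloro-3,7,10,11-tetramethyldodeca-2,6,11-triene
Conditions: MeMgBr (1.2 equiv, Et2O), CuBr·SMe2 (3 mol%), (S,Sp)-TaniaPhos [1-[(dimethylamino)(2-diphenylphosphinophenyl)methyl]-2-(diphenylphosphino)ferrocene, C43H39FeNP2] (3.5 mol%), CH2Cl2, −78 °C, 12 h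
Reagents that add atoms: methylmagnesium bromide, C[Mg]Br
Why: Copper-catalysed asymmetric allylic alkylation (SN2′): methyl is delivered to the carbon γ to bromide (C22), creating the methyl stereocentre and the isopropenyl group at once while the allylic chloride (poorer leaving group, fully substituted γ-carbon) is left alone; the ligand enantiomer is chosen by analogy with (E)-1,2-disubstituted allylic bromides to give S, the sense must be confirmed on this 2-methyl-substituted substrate, and the antipodal ligand is used if it is reversed.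

**Step 13**
Reactants: 16 [(2R,3R)-3-[(3R)-3,8-dimethyl-4-methylidenenon-7-en-1-yl]-3-methyloxiran-2-yl]methanol; 21 (2E,6E,10S)-1-chloro-3,7,10,11-tetramethyldodeca-2,6,11-triene
Product: 25 (2R,3R)-2-[(3R)-3,8-dimethyl-4-methylidenenon-7-en-1-yl]-2-methyl-3-[(3E,7E,11S)-4,8,11,12-tetramethyltrideca-3,7,12-trien-1-yl]oxirane (CNP0306316.1), via lithium alkoxide 22 (not isolated), via epoxy triflate 23 (not isolated), via allylbarium chloride 24 (not isolated)
Conditions: BaI2 (1.6 equiv), lithium biphenylide LiC12H10 (3.2 equiv), THF, rt (activated zerovalent barium); −78 °C, 21 (1.5 equiv), 30 min; separately 16 (1.0 equiv), n-BuLi (1.0 equiv), Et2O, −78 °C, then Tf2O (1.0 equiv), 15 min; cannulate into the barium reagent, −78 °C, 1 h; aq. NH4Cl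
Reagents that add atoms: none
Why: Proposed new method: reductive metallation of allylic chloride 21 with activated barium at −78 °C turns C13 from an electrophile into an allyl carbanion that keeps its E geometry and reacts at its α-carbon, and SN2 displacement of the primary triflate in 23 (far more reactive at −78 °C than the hindered trisubstituted oxirane) forms C12–C13 without touching any stereocentre; the closest known reaction types are the barium-mediated α,α′-selective cross-coupling of allylic halides, which tolerates a trisubstituted epoxide in the electrophile, and the displacement of 2,3-epoxy triflates and tosylates by sulfonyl carbanions and cuprates.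

**Compound list**

1 | geraniol, (2E)-3,7-dimethylocta-2,6-dien-1-ol | CC(C)=CCC/C(C)=C/CO | starting material
2 | geranyl tert-butyldimethylsilyl ether | CC(C)=CCC/C(C)=C/CO[Si](C)(C)C(C)(C)C | intermediate
3 | secondary ozonide of 2 at the 6,7-alkene (3,3-dimethyl-1,2,4-trioxolane carrying the silyloxy-methylhexenyl chain at C5) | CC1(C)OOC(CC/C(C)=C/CO[Si](C)(C)C(C)(C)C)O1 | intermediate (not isolated)
4 | (4E)-6-[(tert-butyldimethylsilyl)oxy]-4-methylhex-4-en-1-ol | OCCC/C(C)=C/CO[Si](C)(C)C(C)(C)C | intermediate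
5 | (4E)-6-[(tert-butyldimethylsilyl)oxy]-4-methylhex-4-en-1-yl N,N-diisopropylcarbamate | CC(C)N(C(C)C)C(=O)OCCC/C(C)=C/CO[Si](C)(C)C(C)(C)C | intermediate
6 | (R)-α-lithio derivative of carbamate 5 (lithium on the carbamate-bearing carbon) | [Li][C@@H](OC(=O)N(C(C)C)C(C)C)CC/C(C)=C/CO[Si](C)(C)C(C)(C)C | intermediate (not isolated)
7 | lithium methyl(pinacolato)borate complex of 6 (boron in place of lithium, configuration retained) | [Li+].C[B-]1(OC(C)(C)C(C)(C)O1)[C@@H](OC(=O)N(C(C)C)C(C)C)CC/C(C)=C/CO[Si](C)(C)C(C)(C)C | intermediate (not isolated)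
8 | tert-butyldimethyl{[(2E,6R)-3-methyl-6-(4,4,5,5-tetramethyl-1,3,2-dioxaborolan-2-yl)hept-2-en-1-yl]oxy}silane | C[C@@H](B1OC(C)(C)C(C)(C)O1)CC/C(C)=C/CO[Si](C)(C)C(C)(C)C | intermediate
9 | 6-methylhept-5-en-2-one | CC(=O)CCC=C(C)C | starting material
10 | N′-[(2E)-6-methylhept-5-en-2-ylidene]-2,4,6-tri(propan-2-yl)benzenesulfonohydrazide | C/C(CCC=C(C)C)=N\NS(=O)(=O)c1c(C(C)C)cc(C(C)C)cc1C(C)C | intermediate
11 | (6-methylhepta-1,5-dien-2-yl)lithium | [Li]C(=C)CCC=C(C)C | intermediate (not isolated)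
12 | lithium alkenyl(alkyl)(pinacolato)borate complex of 8 and 11 (C7 R) | [Li+].C=C(CCC=C(C)C)[B-]1(OC(C)(C)C(C)(C)O1)[C@H](C)CC/C(C)=C/CO[Si](C)(C)C(C)(C)C | intermediate (not isolated)
13 | β-iodoalkyl pinacol boronate (C6 carries Bpin, CH2I, the 4-methylpent-3-enyl chain and C7; C7 R) | ICC(CCC=C(C)C)(B1OC(C)(C)C(C)(C)O1)[C@H](C)CC/C(C)=C/CO[Si](C)(C)C(C)(C)C | intermediate (not isolated)
14 | tert-butyldimethyl{[(2E,6R)-3,6,11-trimethyl-7-methylidenedodeca-2,10-dien-1-yl]oxy}silane | C=C(CCC=C(C)C)[C@H](C)CC/C(C)=C/CO[Si](C)(C)C(C)(C)C | intermediate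
15 | (2E,6R)-3,6,11-trimethyl-7-methylidenedodeca-2,10-dien-1-ol | C=C(CCC=C(C)C)[C@H](C)CC/C(C)=C/CO | intermediate
16 | [(2R,3R)-3-[(3R)-3,8-dimethyl-4-methylidenenon-7-en-1-yl]-3-methyloxiran-2-yl]methanol | C=C(CCC=C(C)C)[C@H](C)CC[C@@]1(C)O[C@@H]1CO | intermediate
17 | (2E,6E)-farnesol | CC(C)=CCC/C(C)=C/CC/C(C)=C/CO | starting material
18 | (2E,6E)-1-chloro-3,7,11-trimethyldodeca-2,6,10-triene | CC(C)=CCC/C(C)=C/CC/C(C)=C/CCl | intermediate
19 | (2E,6E,10E)-12-chloro-2,6,10-trimethyldodeca-2,6,10-trien-1-ol | OC/C(C)=C/CC/C(C)=C/CC/C(C)=C/CCl | intermediate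
20 | (2E,6E,10E)-1-bromo-12-chloro-2,6,10-trimethyldodeca-2,6,10-triene | BrC/C(C)=C/CC/C(C)=C/CC/C(C)=C/CCl | intermediate
21 | (2E,6E,10S)-1-chloro-3,7,10,11-tetramethyldodeca-2,6,11-triene | ClC/C=C(\C)CC/C=C(\C)CC[C@H](C)C(=C)C | intermediate
22 | lithium alkoxide of 16 | [Li+].C=C(CCC=C(C)C)[C@H](C)CC[C@@]1(C)O[C@@H]1C[O-] | intermediate (not isolated)
23 | [(2R,3R)-3-[(3R)-3,8-dimethyl-4-methylidenenon-7-en-1-yl]-3-methyloxiran-2-yl]methyl trifluoromethanesulfonate | C=C(CCC=C(C)C)[C@H](C)CC[C@@]1(C)O[C@@H]1COS(=O)(=O)C(F)(F)F | intermediate (not isolated)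
24 | [(2E,6E,10S)-3,7,10,11-tetramethyldodeca-2,6,11-trien-1-yl]barium chloride | Cl[Ba]C/C=C(\C)CC/C=C(\C)CC[C@H](C)C(=C)C | intermediate (not isolated)
25 | (2R,3R)-2-[(3R)-3,8-dimethyl-4-methylidenenon-7-en-1-yl]-2-methyl-3-[(3E,7E,11S)-4,8,11,12-tetramethyltrideca-3,7,12-trien-1-yl]oxirane | C=C(CCC=C(C)C)[C@H](C)CC[C@@]1(C)O[C@@H]1CC/C=C(\C)CC/C=C(\C)CC[C@H](C)C(=C)C | target

**Step count**

Total: 13 steps. Longest linear sequence: 8 steps (1, 2, 3, 4, 6, 7, 8, 13; geraniol to 25).

**Steps most likely to fail, and fallbacks**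

Step 13 (barium-mediated union). The allylbarium may attack sulfur of the triflate, couple through its γ-carbon or open the oxirane. The fallback sets out from 21 (with triflate 23 made from 16 as in step 13) and comes back at 25. Chloride 21 with PhSO2Na in DMF gives [(2E,6E,10S)-3,7,10,11-tetramethyldodeca-2,6,11-trien-1-yl]sulfonylbenzene F1. Its lithio derivative (n-BuLi, THF/DMPU, −78 °C) is alkylated at the sulfonyl-bearing carbon by 23 to give the 13-(phenylsulfonyl) derivative of 25 F2 as both C13 epimers. PdCl2(dppp) (5 mol%) with LiBHEt3 in THF at −20 °C then removes the sulfonyl group without moving the 14,15-alkene and gives 25.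

Step 12 (copper-catalysed SN2′ methylation). The enantioselectivity and facial sense on a 2-methyl-substituted allylic bromide with MeMgBr are not secured, and direct SN2 attack or reaction at the allylic chloride may compete. The fallback sets out from 2 and comes back at 21; it builds C22 with the same reagent-controlled boron chemistry as C7.
- SeO2/t-BuOOH on 2 gives (2E,6E)-8-[(tert-butyldimethylsilyl)oxy]-2,6-dimethylocta-2,6-dien-1-ol F3.
- CBr4/PPh3 gives {[(2E,6E)-8-bromo-3,7-dimethylocta-2,6-dien-1-yl]oxy}(tert-butyl)dimethylsilane F4.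
- CH2(Bpin)2 with NaOt-Bu in THF (deborylative alkylation) gives the homoallylic boronic ester tert-butyldimethyl{[(2E,6E)-3,7-dimethyl-9-(4,4,5,5-tetramethyl-1,3,2-dioxaborolan-2-yl)nona-2,6-dien-1-yl]oxy}silane F5.
- Homologation with ethyl N,N-diisopropylcarbamate after its deprotonation by s-BuLi/(+)-sparteine (then MgBr2·OEt2, reflux) gives tert-butyldimethyl{[(2E,6E,10S)-3,7-dimethyl-10-(4,4,5,5-tetramethyl-1,3,2-dioxaborolan-2-yl)undeca-2,6-dien-1-yl]oxy}silane F6.
- Zweifel olefination with isopropenyllithium (2-bromopropene, t-BuLi), then I2 and NaOMe, gives tert-butyldimethyl{[(2E,6E,10S)-3,7,10,11-tetramethyldodeca-2,6,11-trien-1-yl]oxy}silane F7.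
- TBAF gives (2E,6E,10S)-3,7,10,11-tetramethyldodeca-2,6,11-trien-1-ol F8, and PPh3/CCl4 gives 21.

Step 6 (Zweifel olefination with a Shapiro-derived vinyllithium). The sulfinate and excess iodine may interfere, or the hindered ate complex may form poorly. The fallback sets out from 8 and comes back at 14; it introduces C6 as an sp3 carbon and makes the alkene by carbonyl olefination.
- 5-Methylhex-4-en-1-yl N,N-diisopropylcarbamate F9 (from the commercial alcohol and i-Pr2NCOCl) is lithiated with s-BuLi/TMEDA and added to 8; MgBr2·OEt2 at reflux brings about migration of C7 with retention to give tert-butyldimethyl{[(2E,6R)-3,6,11-trimethyl-7-(4,4,5,5-tetramethyl-1,3,2-dioxaborolan-2-yl)dodeca-2,10-dien-1-yl]oxy}silane F10 (both C7-boryl epimers).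
- NaOH/H2O2 gives (2E,6R)-1-[(tert-butyldimethylsilyl)oxy]-3,6,11-trimethyldodeca-2,10-dien-7-ol F11.
- Dess–Martin periodinane gives (2E,6R)-1-[(tert-butyldimethylsilyl)oxy]-3,6,11-trimethyldodeca-2,10-dien-7-one F12.
- Salt-free Ph3P=CH2 (THF, −78 → 0 °C) gives 14.

**Further compounds**

F1 | step 13 | [(2E,6E,10S)-3,7,10,11-tetramethyldodeca-2,6,11-trien-1-yl]sulfonylbenzene | O=S(=O)(C/C=C(\C)CC/C=C(\C)CC[C@H](C)C(=C)C)c1ccccc1
F2 | step 13 | 13-(phenylsulfonyl) derivative of 25 (sulfonyl on the chain carbon next to the new bond, both epimers) | C=C(CCC=C(C)C)[C@H](C)CC[C@@]1(C)O[C@@H]1CC(/C=C(\C)CC/C=C(\C)CC[C@H](C)C(=C)C)S(=O)(=O)c1ccccc1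
F3 | step 12 | (2E,6E)-8-[(tert-butyldimethylsilyl)oxy]-2,6-dimethylocta-2,6-dien-1-ol | OC/C(C)=C/CC/C(C)=C/CO[Si](C)(C)C(C)(C)C
F4 | step 12 | {[(2E,6E)-8-bromo-3,7-dimethylocta-2,6-dien-1-yl]oxy}(tert-butyl)dimethylsilane | BrC/C(C)=C/CC/C(C)=C/CO[Si](C)(C)C(C)(C)C
F5 | step 12 | tert-butyldimethyl{[(2E,6E)-3,7-dimethyl-9-(4,4,5,5-tetramethyl-1,3,2-dioxaborolan-2-yl)nona-2,6-dien-1-yl]oxy}silane | CC1(C)OB(CC/C(C)=C/CC/C(C)=C/CO[Si](C)(C)C(C)(C)C)OC1(C)C
F6 | step 12 | tert-butyldimethyl{[(2E,6E,10S)-3,7-dimethyl-10-(4,4,5,5-tetramethyl-1,3,2-dioxaborolan-2-yl)undeca-2,6-dien-1-yl]oxy}silane | C[C@H](B1OC(C)(C)C(C)(C)O1)CC/C(C)=C/CC/C(C)=C/CO[Si](C)(C)C(C)(C)C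
F7 | step 12 | tert-butyldimethyl{[(2E,6E,10S)-3,7,10,11-tetramethyldodeca-2,6,11-trien-1-yl]oxy}silane | C=C(C)[C@@H](C)CC/C(C)=C/CC/C(C)=C/CO[Si](C)(C)C(C)(C)C
F8 | step 12 | (2E,6E,10S)-3,7,10,11-tetramethyldodeca-2,6,11-trien-1-ol | C=C(C)[C@@H](C)CC/C(C)=C/CC/C(C)=C/CO
F9 | step 6 | 5-methylhex-4-en-1-yl N,N-diisopropylcarbamate | CC(C)=CCCCOC(=O)N(C(C)C)C(C)C
F10 | step 6 | tert-butyldimethyl{[(2E,6R)-3,6,11-trimethyl-7-(4,4,5,5-tetramethyl-1,3,2-dioxaborolan-2-yl)dodeca-2,10-dien-1-yl]oxy}silane | CC(C)=CCCC(B1OC(C)(C)C(C)(C)O1)[C@H](C)CC/C(C)=C/CO[Si](C)(C)C(C)(C)C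
F11 | step 6 | (2E,6R)-1-[(tert-butyldimethylsilyl)oxy]-3,6,11-trimethyldodeca-2,10-dien-7-ol | CC(C)=CCCC(O)[C@H](C)CC/C(C)=C/CO[Si](C)(C)C(C)(C)C
F12 | step 6 | (2E,6R)-1-[(tert-butyldimethylsilyl)oxy]-3,6,11-trimethyldodeca-2,10-dien-7-one | CC(C)=CCCC(=O)[C@H](C)CC/C(C)=C/CO[Si](C)(C)C(C)(C)C
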